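## Structural features

Bisoflavolin J is an achiral dimer of two isoflavones (3-aryl-4H-chromen-4-ones). Unit 1 is an 8-chloro-7-hydroxyisoflavone and unit 2 a 7,4'-dihydroxyisoflavone; their only link is a diaryl ether from O4' of ring B of unit 1 to C8 of ring A of unit 2. There is no stereocentre, so the problems are positional. Ring A of unit 1 carries O1 (on C8a), Cl (C8) and OH (C7) on three neighbouring carbons; ring A of unit 2 carries O1, the aryloxy group and OH in the same 1,2,3 pattern. The fragile groups are the three free phenols (C7–OH of each unit, C4'–OH of unit 2), the two pyranone rings (opened at C2 by aqueous hydroxide) and the aryl C–Cl bond (lost under hydrogenolysis). The real difficulty is regiochemical: a late electrophilic chlorination would have to choose between ring A of unit 1, ring A of unit 2 and the positions next to the 4'-hydroxyl, and the ether must be made at a carbon flanked by two oxygens. The key step uses the fact that C8a–C8(Cl)–C7 of unit 1 is the O=C–CHCl–C=O unit of 2-chlorocyclohexane-1,3-dione and that C6, C5 and C4a are its three methylenes. Ring A is therefore carried as a dihydro ring with the chlorine already in place while ring C (O1, C2, C3, C4) is annulated onto it. The symmetric trioxygenation of ring A of unit 2 maps onto 2,6-dimethoxyphenol, so the hindered ether oxygen arrives with a commercial phenol.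

## Logic of the disconnections

17 to 14 and 15 (through 16). The cuts are C4–C4a of unit 2 and both bonds to C2 of unit 2 (C2–C3 and O1–C2). In 14 the ring that becomes ring A of unit 2 is a 2-aryloxyresorcinol, whose most nucleophilic carbon (ortho to one hydroxyl, para to the other, two equivalent sites) is exactly C4a. This removes ring C and ring B of unit 2 in one operation and leaves the commercial acid 15. The forward step must acylate this ring in preference to ring A of unit 1, and 16 must take up one carbon at its benzylic methylene and cyclise with free phenols present.

14 to 13. The cuts are three O–CH3 bonds. The methyl groups are what allows the enolate and oxidation chemistry earlier; two come in with 3 and one with 2, so no protection step is spent. The forward step needs a Lewis acid that cleaves three aryl methyl ethers and spares the diaryl ether, the pyranone and the C–Cl bond.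

13 to 12. Two hydrogens are put back on C5 and C6 of unit 1. One oxidation level down, ring A is a cyclohexadiene that derives from a cyclohexane-1,3-dione, so the chlorine need never be introduced on an arene. The forward step needs a dehydrogenation that leaves the electron-rich trioxygenated ring alone.

12 to 2 and 9 (through 10 and 11). The cuts are C4–C4a and O1–C2 of unit 1. This separates a three-carbon acyl unit that already carries ring B and the ether from a six-carbon ring that already carries chlorine and the C7 oxygen. The forward step needs kinetic deprotonation of 2 at its saturated α' carbon, acylation at carbon and not oxygen, and closure by the ring enol oxygen onto the alkoxy-bearing alkene carbon.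

9 to 8 to 7. The cuts are the acyl C–Cl bond and the ester O–CH3 bond, pure activation. The enol ether must survive hydroxide and the chlorinating agent.

7 to 5 (through 6). The cuts are the C=C bond to the future C2 of unit 1 and the enol O–CH3 bond. C2 is at the oxidation level of formate, so it is added as a formate ester to the benzylic carbon. The forward step needs O-methylation rather than C-methylation; alkene geometry is not critical.

5 to 3 and 4. The cut is the diaryl ether bond on the side of ring B of unit 1, so that the oxygen stays with the symmetric, doubly ortho-substituted phenol. Both pieces are commercial. The forward step needs a copper catalyst that accepts a hindered phenol and tolerates an enolisable ester.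

2 to 1. The cut is the enol ether O–CH3 bond. Because 1 is symmetric, only one enol ether can form.

## Other disconnections considered

Alternative 1: The cut is C3–C4 in both units at once. Forward, the bis(chalcone epoxide) A2 would be treated with BF3·OEt2; each epoxide opens at its benzylic carbon and each aroyl group shifts to it, giving the bis(α-formyl deoxybenzoin) A1 as its bis-enol. Removal of the two benzyl groups and cyclodehydration would then give the trimethyl ether A3.
- In its favour: one metal-free operation prepares both pyranone rings, and the chalcones come from simple aldol condensations. Treating both units with the same key step is a point on which it is better than the chosen plan, which needs two different annulations.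
- Against it here: the two epoxides differ in benzylic stabilisation (anisyl against aryloxyphenyl), so one opens much faster and the anisyl epoxide is very acid-labile. Aryl migration and fluorohydrin formation compete with the aroyl shift, and A1 can lose its formyl groups. Two benzyl ethers are needed to keep the ortho oxygens from attacking the epoxides, and they must be removed without hydrogenolysis because of the C–Cl bond. The central building block would carry an aldehyde on one ring and a methyl ketone on the other, so the two condensations need an extra masking step.
- Comparison: the chlorine position would be bought in a pre-chlorinated aromatic starting material, which is equal to buying a pre-chlorinated dione. Mechanistically it is a cationic rearrangement with two migratory competitions in each half, against an enolate acylation with one regiochemical question. An estimated 12 to 14 operations stand against 9.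

Alternative 2: The cuts are C3–C1' and O1–C2 in both units. Forward, the bis(2'-hydroxychalcone) A4 would be treated with Tl(NO3)3 in methanol and trimethyl orthoformate, so that both para-oxygenated aryl groups shift from the β to the α carbon, and then with HCl to close both pyranones, giving A3.
- In its favour: it follows the biosynthetic logic, it works with free ortho hydroxyls, and A3 is one demethylation from the target. With one operation after the key step against three, it is better than the chosen plan on this point.
- Against it here: more than two equivalents of toxic trivalent thallium are needed. The aryloxyphenyl group migrates less readily than anisyl. The free, electron-rich phenolic ring of unit 2 can be oxidised by the same reagent. Two rearrangements in one molecule multiply the losses, and the building-block problem of alternative 1 returns.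
- Comparison: the chlorine is again bought with an aromatic starting material (equal). An estimated 10 to 11 operations are close to the chosen plan (nearly equal). The decisive difference is an oxidative heavy-metal step on a substrate with an oxidisable phenol, against non-oxidative enolate chemistry followed by one quinone dehydrogenation.

Alternative 3: The cuts are C7–C8 and C4a–C5 of ring A of unit 2. Forward, the dianion of A6 (made with LiN(i-Pr)2) would be acylated at its γ carbon by A7; acid then unmasks the aldehyde, and aldol closure with dehydration gives the benzoate A5.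
- In its favour: A6 comes from O-alkylation of a phenol, so the hindered ether oxygen is attached by an SN2 reaction before the arene exists. This is better than the copper coupling of the chosen plan. The arene also forms by dehydration, with no dehydrogenation step (also better).
- Against it here: A7 is enolisable and can lose methoxide under strong base. The γ carbanion bears an aryloxy group and is a poorer nucleophile, and the acidic acylation product consumes further dianion. The effort goes into a ring whose substitution pattern is commercial in symmetric form, while the chlorinated ring is left to conventional aromatic chemistry: the bromide of A5 would be converted to a boronate and coupled (Pd(PPh3)4) with the iodochromone A8. The ester of A5 must still be turned into a deoxybenzoin and its two hydroxyls told apart.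
- Comparison: mechanistically it is the same family as the chosen key step (enolate acylation, then closure), so equal there. Structurally it solves the easier ring. An estimated 13 to 15 operations stand against 9.

Key step: step 6

Remark on the structures: carbons C1, C2 and C3 of 2 map onto C8a, C8 and C7 of unit 1, and the E descriptor of 9 (methoxy trans to the acyl carbon) is consistent with its structure, so the constitution of both key-step partners is kept. Two things are changed in how the step is run: two equivalents of enolate are used because the diketone is more acidic than 2, and the ring is closed with acid rather than by the diketonate. The sequence after the key step is also shortened: global demethylation comes first, then a one-flask acylation and ring closure.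
Assumption: 4 is bought as the iodide; the bromide would serve at a somewhat higher temperature.

## Route

Step 1
Reactants: 1 2-chlorocyclohexane-1,3-dione
Product: 2 2-chloro-3-methoxycyclohex-2-en-1-one
Conditions: HC(OMe)3, MeOH, TsOH·H2O (cat.), rt
Reagents that add atoms: trimethyl orthoformate, COC(OC)OC; methanol, CO (the methoxy group comes from their common pool)
Why: Acid-catalysed vinylogous esterification (enol ether formation) of a cyclic 1,3-dione; the dione is symmetric, so only one enol ether can form, and the orthoformate removes the water.

Step 2
Reactants: 3 2,6-dimethoxyphenol; 4 methyl 2-(4-iodophenyl)acetate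
Product: 5 methyl 2-[4-(2,6-dimethoxyphenoxy)phenyl]acetate
Conditions: CuI (10 mol %), picolinic acid (20 mol %), K3PO4, DMSO, 90 °C, Ar
Reagents that add atoms: none
Why: Ullmann-type diaryl ether synthesis with picolinate-ligated monovalent copper, a ligand system that accepts doubly ortho-substituted phenols; phosphate is too weak a base to enolise or cleave the ester, and air is excluded because the phenol is easily oxidised.

Step 3
Reactants: 5 methyl 2-[4-(2,6-dimethoxyphenoxy)phenyl]acetate
Product: 7 methyl (E)-2-[4-(2,6-dimethoxyphenoxy)phenyl]-3-methoxyprop-2-enoate, via sodium formyl enolate 6 (not isolated)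
Conditions: NaH, HCO2Me, DMF, 0 °C to rt; then Me2SO4, rt
Reagents that add atoms: methyl formate, COC=O; dimethyl sulfate, COS(=O)(=O)OC
Why: Crossed Claisen condensation with a non-enolisable formate gives the stabilised enolate 6, and the hard sulfate electrophile methylates it on oxygen; the E isomer (methoxy trans to the ester) is the usual and thermodynamically preferred outcome for 2-aryl-3-methoxyacrylates, and the geometry is not carried beyond step 6.

Step 4
Reactants: 7 methyl (E)-2-[4-(2,6-dimethoxyphenoxy)phenyl]-3-methoxyprop-2-enoate
Product: 8 (E)-2-[4-(2,6-dimethoxyphenoxy)phenyl]-3-methoxyprop-2-enoic acid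
Conditions: LiOH·H2O, THF–MeOH–H2O, rt; then 1 M HCl to pH 3, 0 °C
Reagents that add atoms: lithium hydroxide, [Li+].[OH-] (supplies the carboxyl oxygen)
Why: Saponification by acyl substitution; exchange of the β-methoxy group with the methanol co-solvent is degenerate, and cold, brief acidification frees the acid without hydrolysing the enol ether.

Step 5
Reactants: 8 (E)-2-[4-(2,6-dimethoxyphenoxy)phenyl]-3-methoxyprop-2-enoic acid
Product: 9 (E)-2-[4-(2,6-dimethoxyphenoxy)phenyl]-3-methoxyprop-2-enoyl chloride
Conditions: (COCl)2, DMF (cat.), CH2Cl2, 0 °C to rt
Reagents that add atoms: oxalyl chloride, O=C(Cl)C(Cl)=O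
Why: Standard acid chloride formation through the catalytic chloroiminium species; 9 has no α-hydrogen and cannot form a ketene, and the crude chloride should be concentrated and used at once.

Step 6
Reactants: 2 2-chloro-3-methoxycyclohex-2-en-1-one; 9 (E)-2-[4-(2,6-dimethoxyphenoxy)phenyl]-3-methoxyprop-2-enoyl chloride
Product: 12 8-chloro-3-[4-(2,6-dimethoxyphenoxy)phenyl]-7-methoxy-5,6-dihydro-4H-chromen-4-one, via lithium dienolate 10 (not isolated), via acylated diketone 11 (not isolated)
Conditions: 2 (2.2 equiv), LiN(i-Pr)2 (2.1 equiv), THF, −78 °C; 9 (1.0 equiv), −78 to −20 °C; then CF3CO2H (excess), CH2Cl2, −78 °C to rt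
Reagents that add atoms: none
Why: The hindered amide at −78 °C removes a proton from the saturated α' methylene of 2 under kinetic control (Stork–Danheiser-type enolisation), and the carbon terminus of dienolate 10 attacks the acyl chloride carbon of 9, forming the bond that becomes C4–C4a. Because 11 is more acidic than 2, a second equivalent of 10 serves as base, which is why the cheap ketone 2 and not 9 is in excess; the slight excess of 2 over the amide leaves no free amide to attack 9. Acid then converts the diketonate into the chelated enol 11 and activates the acryloyl carbonyl, so that the ring enol oxygen adds to the methoxy-bearing carbon and methanol is lost, forming O1–C2. The closest known reaction types are the C-acylation of kinetic 3-alkoxycyclohexenone enolates by acid chlorides and the γ-pyranone synthesis from ketone enolates and β-methoxyacryloyl chlorides completed with acid. The pyranone closes by a 6-endo-trig addition–elimination at oxygen, and no other oxygen of 11 can reach an electrophilic carbon through a five- or six-membered transition state. No stereocentre is created, and because the methoxy-bearing carbon passes through an sp3 stage, the alkene geometry of 9 is not transferred. The step needs α' rather than γ deprotonation (secured by low temperature and the bulky base) and C- rather than O-acylation (favoured by the lithium counter-ion in THF and by an acid chloride that cannot react as a ketene).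

Step 7
Reactants: 12 8-chloro-3-[4-(2,6-dimethoxyphenoxy)phenyl]-7-methoxy-5,6-dihydro-4H-chromen-4-one
Product: 13 8-chloro-3-[4-(2,6-dimethoxyphenoxy)phenyl]-7-methoxy-4H-chromen-4-one
Conditions: DDQ (1.3 equiv), 1,4-dioxane, 80 °C
Reagents that add atoms: none
Why: Quinone dehydrogenation: hydride abstraction from C5 gives a cation stabilised by O1 and the C7 methoxy group, and loss of the C6 proton aromatises ring A; the trioxygenated ring has no benzylic hydrogen to lose.

Step 8
Reactants: 13 8-chloro-3-[4-(2,6-dimethoxyphenoxy)phenyl]-7-methoxy-4H-chromen-4-one
Product: 14 8-chloro-3-[4-(2,6-dihydroxyphenoxy)phenyl]-7-hydroxy-4H-chromen-4-one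
Conditions: BBr3 (6 equiv), CH2Cl2, −78 °C to rt; then H2O, 0 °C
Reagents that add atoms: none
Why: Lewis-acid ether cleavage: each methoxy oxygen complexes BBr3 and bromide attacks the methyl group by SN2; diaryl ethers, the pyranone and the aryl chloride do not react under these conditions.

Step 9
Reactants: 14 8-chloro-3-[4-(2,6-dihydroxyphenoxy)phenyl]-7-hydroxy-4H-chromen-4-one; 15 2-(4-hydroxyphenyl)acetic acid
Product: 17 bisoflavolin J, via deoxybenzoin 16 (not isolated)
Conditions: BF3·OEt2, 85 °C; then DMF, MsCl, 70 °C; aq. NaOAc
Reagents that add atoms: N,N-dimethylformamide, CN(C)C=O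
Why: Friedel–Crafts (Fries-type) acylation in BF3·OEt2 goes to the resorcinol ring of 14, ortho to one hydroxyl and para to the other (two equivalent sites), while ring A of unit 1 is deactivated by its complexed carbonyl. The chelated deoxybenzoin 16 then condenses at its benzylic methylene with the iminium reagent from DMF and MsCl and cyclises with loss of dimethylamine (the deoxybenzoin route to isoflavones, known to work on unprotected polyhydroxy substrates).

## Compound list

1 | 2-chlorocyclohexane-1,3-dione | O=C1CCCC(=O)C1Cl | starting material
2 | 2-chloro-3-methoxycyclohex-2-en-1-one | COC1=C(Cl)C(=O)CCC1 | intermediate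
3 | 2,6-dimethoxyphenol | COc1cccc(OC)c1O | starting material
4 | methyl 2-(4-iodophenyl)acetate | COC(=O)Cc1ccc(I)cc1 | starting material
5 | methyl 2-[4-(2,6-dimethoxyphenoxy)phenyl]acetate | COC(=O)Cc1ccc(Oc2c(OC)cccc2OC)cc1 | intermediate
6 | sodium enolate of methyl 2-[4-(2,6-dimethoxyphenoxy)phenyl]-3-oxopropanoate (configurationally mobile) | [Na+].[O-]C=C(C(=O)OC)c1ccc(Oc2c(OC)cccc2OC)cc1 | intermediate (not isolated)
7 | methyl (E)-2-[4-(2,6-dimethoxyphenoxy)phenyl]-3-methoxyprop-2-enoate | CO/C=C(/C(=O)OC)c1ccc(Oc2c(OC)cccc2OC)cc1 | intermediate
8 | (E)-2-[4-(2,6-dimethoxyphenoxy)phenyl]-3-methoxyprop-2-enoic acid | CO/C=C(/C(=O)O)c1ccc(Oc2c(OC)cccc2OC)cc1 | intermediate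
9 | (E)-2-[4-(2,6-dimethoxyphenoxy)phenyl]-3-methoxyprop-2-enoyl chloride | CO/C=C(/C(Cl)=O)c1ccc(Oc2c(OC)cccc2OC)cc1 | intermediate
10 | lithium 6-chloro-5-methoxycyclohexa-1,5-dien-1-olate (α' enolate of 2) | [Li+].[O-]C1=CCCC(OC)=C1Cl | intermediate (not isolated)
11 | 2-chloro-6-{(E)-2-[4-(2,6-dimethoxyphenoxy)phenyl]-3-methoxyprop-2-enoyl}-3-methoxycyclohex-2-en-1-one, drawn as its chelated ring enol | COC1=C(Cl)C(O)=C(CC1)C(=O)/C(=C/OC)c1ccc(Oc2c(OC)cccc2OC)cc1 | intermediate (not isolated)
12 | 8-chloro-3-[4-(2,6-dimethoxyphenoxy)phenyl]-7-methoxy-5,6-dihydro-4H-chromen-4-one | COC1=C(Cl)C2=C(CC1)C(=O)C(c1ccc(Oc3c(OC)cccc3OC)cc1)=CO2 | intermediate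
13 | 8-chloro-3-[4-(2,6-dimethoxyphenoxy)phenyl]-7-methoxy-4H-chromen-4-one | COc1ccc2c(=O)c(-c3ccc(Oc4c(OC)cccc4OC)cc3)coc2c1Cl | intermediate
14 | 8-chloro-3-[4-(2,6-dihydroxyphenoxy)phenyl]-7-hydroxy-4H-chromen-4-one | Oc1ccc2c(=O)c(-c3ccc(Oc4c(O)cccc4O)cc3)coc2c1Cl | intermediate
15 | 2-(4-hydroxyphenyl)acetic acid | OC(=O)Cc1ccc(O)cc1 | starting material
16 | 8-chloro-3-(4-{2,6-dihydroxy-3-[2-(4-hydroxyphenyl)acetyl]phenoxy}phenyl)-7-hydroxy-4H-chromen-4-one | Oc1ccc2c(=O)c(-c3ccc(Oc4c(O)ccc(C(=O)Cc5ccc(O)cc5)c4O)cc3)coc2c1Cl | intermediate (not isolated)
17 | bisoflavolin J, 8-chloro-7-hydroxy-3-(4-{[7-hydroxy-3-(4-hydroxyphenyl)-4-oxo-4H-chromen-8-yl]oxy}phenyl)-4H-chromen-4-one | O=c1c(-c2ccc(Oc3c(O)ccc4c(=O)c(-c5ccc(O)cc5)coc34)cc2)coc2c(Cl)c(O)ccc12 | target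

## Step count and least certain steps

Total: 9 steps. Longest linear sequence: 8 steps (steps 2 to 9, from 3 and 4); step 1 is a one-step side branch that joins at step 6.

Step 6 (key step). The most likely failure is acylation of dienolate 10 at oxygen instead of carbon, because the acid chloride is hindered and electronically deactivated. Proton transfer from the acidic diketone can also stall conversion, and ring closure can remain incomplete if the acid is too weak in the ethereal medium. Fallback, from 9 and 2, back at 12: 9 would be reduced with LiAlH(OtBu)3 in THF at −78 °C to (E)-2-[4-(2,6-dimethoxyphenoxy)phenyl]-3-methoxyprop-2-enal F1. Addition of F1 to dienolate 10 (made from 2 as in step 6) is an aldol reaction, in which bonding at oxygen leads nowhere, and should give 2-chloro-6-{(E)-1-hydroxy-2-[4-(2,6-dimethoxyphenoxy)phenyl]-3-methoxyprop-2-en-1-yl}-3-methoxycyclohex-2-en-1-one F2 as a mixture of diastereomers. Oxidation with Dess–Martin periodinane (NaHCO3 buffer) would give 11, and CF3CO2H in CH2Cl2 would close it to 12.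

Step 2. Oxidative self-coupling of the electron-rich phenol at copper and slow coupling caused by the two ortho substituents are the likely problems; partial ester hydrolysis by wet phosphate is a lesser one. Fallback, from 3, back at 5: nucleophilic aromatic substitution of 3 on 4-fluoroacetophenone (K2CO3, DMF, 140 °C) would give 1-[4-(2,6-dimethoxyphenoxy)phenyl]ethan-1-one F3. A Willgerodt–Kindler reaction (S8, morpholine, 130 °C) would give 2-[4-(2,6-dimethoxyphenoxy)phenyl]-1-(morpholin-4-yl)ethane-1-thione F4. Hydrolysis (KOH, aqueous EtOH, reflux) would give 2-[4-(2,6-dimethoxyphenoxy)phenyl]acetic acid F5, and Fischer esterification (MeOH, H2SO4 cat.) would give 5.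

Step 9. The acylation may stop at O-acylated stages or suffer from poor solubility of the polar triol in BF3·OEt2, and the one-carbon reagent may formylate a phenolic position. Fallback, from 13, back at 16: 13 would be acylated while still methylated with 4-methoxyphenylacetic acid under (CF3CO)2O and catalytic H3PO4, at the position para to one methoxy and ortho to the other, giving 8-chloro-3-(4-{2,6-dimethoxy-3-[2-(4-methoxyphenyl)acetyl]phenoxy}phenyl)-7-methoxy-4H-chromen-4-one F6. BBr3 in CH2Cl2 would cleave all four methyl ethers to give 16, which would be isolated and closed to 17 with BF3·OEt2, DMF and MsCl as in the second half of step 9.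

Step 7. Hydride abstraction may be slow if the quinone is tied up in a charge-transfer complex with the trioxygenated ring, and addition of the hydroquinone to the intermediate cation is possible. Fallback, from 11, back at 13: 11 would be isolated after a neutral quench of step 6 (before acid) and selenenylated at the carbon between its two carbonyls with PhSeCl and pyridine in CH2Cl2, giving 2-chloro-6-{(E)-2-[4-(2,6-dimethoxyphenoxy)phenyl]-3-methoxyprop-2-enoyl}-3-methoxy-6-(phenylselanyl)cyclohex-2-en-1-one F7. Oxidation with H2O2 at 0 °C, syn elimination of the selenoxide and tautomerisation should give the phenol (E)-1-(3-chloro-2-hydroxy-4-methoxyphenyl)-2-[4-(2,6-dimethoxyphenoxy)phenyl]-3-methoxyprop-2-en-1-one F8, which CF3CO2H would close directly to 13.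

## Further compounds

F1 | step 6 | (E)-2-[4-(2,6-dimethoxyphenoxy)phenyl]-3-methoxyprop-2-enal | CO/C=C(/C=O)c1ccc(Oc2c(OC)cccc2OC)cc1
F2 | step 6 | 2-chloro-6-{(E)-1-hydroxy-2-[4-(2,6-dimethoxyphenoxy)phenyl]-3-methoxyprop-2-en-1-yl}-3-methoxycyclohex-2-en-1-one (mixture of diastereomers) | COC1=C(Cl)C(=O)C(CC1)C(O)/C(=C/OC)c1ccc(Oc2c(OC)cccc2OC)cc1
F3 | step 2 | 1-[4-(2,6-dimethoxyphenoxy)phenyl]ethan-1-one | CC(=O)c1ccc(Oc2c(OC)cccc2OC)cc1
F4 | step 2 | 2-[4-(2,6-dimethoxyphenoxy)phenyl]-1-(morpholin-4-yl)ethane-1-thione | S=C(Cc1ccc(Oc2c(OC)cccc2OC)cc1)N1CCOCC1
F5 | step 2 | 2-[4-(2,6-dimethoxyphenoxy)phenyl]acetic acid | OC(=O)Cc1ccc(Oc2c(OC)cccc2OC)cc1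
F6 | step 9 | 8-chloro-3-(4-{2,6-dimethoxy-3-[2-(4-methoxyphenyl)acetyl]phenoxy}phenyl)-7-methoxy-4H-chromen-4-one | COc1ccc(CC(=O)c2ccc(OC)c(Oc3ccc(-c4coc5c(Cl)c(OC)ccc5c4=O)cc3)c2OC)cc1
F7 | step 7 | 2-chloro-6-{(E)-2-[4-(2,6-dimethoxyphenoxy)phenyl]-3-methoxyprop-2-enoyl}-3-methoxy-6-(phenylselanyl)cyclohex-2-en-1-one (racemic) | COC1=C(Cl)C(=O)C(CC1)([Se]c1ccccc1)C(=O)/C(=C/OC)c1ccc(Oc2c(OC)cccc2OC)cc1
F8 | step 7 | (E)-1-(3-chloro-2-hydroxy-4-methoxyphenyl)-2-[4-(2,6-dimethoxyphenoxy)phenyl]-3-methoxyprop-2-en-1-one | COc1ccc(C(=O)/C(=C/OC)c2ccc(Oc3c(OC)cccc3OC)cc2)c(O)c1Cl
A1 | alternative 1 | bis(α-formyl deoxybenzoin) as its (Z,Z)-bis-enol | COc1ccc(C(=O)/C(=C\O)c2ccc(Oc3c(OC)ccc(C(=O)/C(=C\O)c4ccc(OC)cc4)c3OCc3ccccc3)cc2)c(OCc2ccccc2)c1Cl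
A2 | alternative 1 | bis(trans-chalcone epoxide), one of two racemic diastereomers shown | COc1ccc(C(=O)[C@H]5O[C@@H]5c2ccc(Oc3c(OC)ccc(C(=O)[C@H]6O[C@@H]6c4ccc(OC)cc4)c3OCc3ccccc3)cc2)c(OCc2ccccc2)c1Cl
A3 | alternative 2 | tri-O-methylbisoflavolin J | O=c1c(-c2ccc(Oc3c(OC)ccc4c(=O)c(-c5ccc(OC)cc5)coc34)cc2)coc2c(Cl)c(OC)ccc12
A4 | alternative 2 | (E,E)-bis(2'-hydroxychalcone) | COc1ccc(C(=O)/C=C/c2ccc(Oc3c(OC)ccc(C(=O)/C=C/c4ccc(OC)cc4)c3O)cc2)c(O)c1Cl
A5 | alternative 3 | methyl 3-(4-bromophenoxy)-2,4-dihydroxybenzoate | COC(=O)c1ccc(O)c(Oc2ccc(Br)cc2)c1O
A6 | alternative 3 | methyl 4-(4-bromophenoxy)-3-oxobutanoate | COC(=O)CC(=O)COc1ccc(Br)cc1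
A7 | alternative 3 | methyl 3,3-dimethoxypropanoate | COC(=O)CC(OC)OC
A8 | alternative 3 | 8-chloro-3-iodo-7-methoxy-4H-chromen-4-one | COc1ccc2c(=O)c(I)coc2c1Cl
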